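**Plan**
- Retrosynthesis: the interflavan bond C4 (ring C)–C8 (ring D) is cut first, giving a flavan-4-yl cation and (−)-epigallocatechin as the nucleophile. Ring C of the upper unit is then cut at O1–C8a and C2–C3, a formal [4+2] of an aldehyde C=O across a C3-nucleophile/C8a-electrophile 1,4-dipole.
- Enabling feature: C8a of the 5-deoxy ring A is ortho to C4a–C4. With C4 as a ketone, C3–H becomes an enolate donor and a C8a–F bond becomes SNAr-active. The same C4 oxygen later leaves to form the interflavan bond, the cation being stabilised by the 7-oxygen para to C4a.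
- Forward order: rings A and B are bought as arenes, ring C is closed in step 3, rings D, E and F come intact from epigallocatechin, the halves are joined at C4–C8, and ten benzyl ethers fall last.
- Stereochemistry: C2/C3 trans by thermodynamic control in step 3; absolute configuration by kinetic resolution in the transfer hydrogenation of step 4; C4 by attack anti to the 3-benzyloxy group in step 6; the lower unit's two centres from the chiral pool.

Key step: step 3

Remark: 1, 2, 7 and 13 are taken as purchasable; 11 is carried as the racemate (its SMILES shows the (2R,3R) enantiomer), and 9 and 10 are diastereomer mixtures that carry no stereodescriptors.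

**Step 1**
Reactants: 1 4-(benzyloxy)-1-bromo-2-fluorobenzene; 2 2-(benzyloxy)-N-methoxy-N-methylacetamide
Product: 5 2-(benzyloxy)-1-[4-(benzyloxy)-2-fluorophenyl]ethan-1-one, via aryllithium 3 (not isolated), via lithium hemiaminal 4 (not isolated)
Conditions: n-BuLi (1.05 equiv), THF, −78 °C; then 2, −78 → 0 °C; 1 M HCl
Reagents that add atoms: none
Why: Bromine–lithium exchange should outrun loss of LiF at −78 °C, and the aryllithium adds only once to the amide because the chelated tetrahedral adduct survives until the acidic quench (Weinreb ketone synthesis); no stereocentre is formed.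

**Step 2**
Reactants: 5 2-(benzyloxy)-1-[4-(benzyloxy)-2-fluorophenyl]ethan-1-one
Product: 6 {[(1Z)-2-(benzyloxy)-1-[4-(benzyloxy)-2-fluorophenyl]ethenyl]oxy}trimethylsilane
Conditions: Me3SiOTf, Et3N, CH2Cl2, 0 °C; non-aqueous work-up, used directly
Reagents that add atoms: trimethylsilyl trifluoromethanesulfonate, C[Si](C)(C)OS(=O)(=O)C(F)(F)F
Why: Soft enolisation of the aryl ketone (silyl enol ether formation) should give the enol silane, expected mainly as the Z isomer, whose geometry is of no consequence because step 3 runs under equilibrating conditions.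

**Step 3**
Reactants: 6 {[(1Z)-2-(benzyloxy)-1-[4-(benzyloxy)-2-fluorophenyl]ethenyl]oxy}trimethylsilane; 7 3,4,5-tris(benzyloxy)benzaldehyde
Product: 11 racemic trans-3,7-bis(benzyloxy)-2-[3,4,5-tris(benzyloxy)phenyl]-2,3-dihydro-4H-chromen-4-one, via ammonium enolate 8 (not isolated), via ammonium aldolate 9 (not isolated), via silyl aldol 10 (not isolated)
Conditions: Bu4N[Ph3SiF2] (10 mol %), 4 Å molecular sieves, THF/DMF, −20 → 23 °C; then AcOH
Reagents that add atoms: none
Why: Proposed new method: catalytic fluoride strips the silyl group from 6 to give the naked enolate 8, whose C3 adds to the aldehyde carbon of 7 (C2–C3 bond; aldolate 9, reversibly parked as silyl ether 10), and the C2 alkoxide of 9 then displaces fluoride from C8a of ring A through a Meisenheimer complex stabilised by the ortho C4 carbonyl (O1–C8a bond); the expelled fluoride desilylates the next molecule of 6 or 10, so the net change is 6 + 7 → 11 + Me3SiF. The closest known reaction types are the fluoride-catalysed Mukaiyama aldol addition of enol silanes and the fluoride-catalysed SNAr etherification of ketone-activated aryl fluorides by silyl ethers; only their coupling through one shared fluoride is new. Ring C closes by addition–elimination at an sp2 carbon whose activating π bond (C8a=C4a, vinylogous to the C4 carbonyl) lies inside the new six-membered ring, that is a 6-endo-trig oxa-addition followed by loss of fluoride. C2 and C3 are both created here: the aldol step is reversible and C3 is epimerisable by enolisation next to C4=O in the catalytic basic medium, so the product should collect as the thermodynamically preferred 2,3-trans isomer with the 2-aryl and 3-benzyloxy groups both pseudo-equatorial, as the racemate. The step needs arylation of the C2 oxygen only, which the benzyl cap on the C3 oxygen secures (a free 3-OH could close a five-membered coumaranone), and it needs ring closure to outrun β-elimination to a chalcone, which the intramolecular carbonyl-activated SNAr and the low standing concentration of base should favour.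

**Step 4**
Reactants: 11 racemic trans-3,7-bis(benzyloxy)-2-[3,4,5-tris(benzyloxy)phenyl]-2,3-dihydro-4H-chromen-4-one
Product: 12 (2R,3S,4R)-3,7-bis(benzyloxy)-2-[3,4,5-tris(benzyloxy)phenyl]-3,4-dihydro-2H-chromen-4-ol
Conditions: RuCl[(S,S)-TsDPEN](p-cymene) (2 mol %), HCO2H/Et3N (1:1), CH2Cl2, 25 °C, stopped near half conversion
Reagents that add atoms: none
Why: In this asymmetric transfer hydrogenation run as a kinetic resolution (a known reaction type for racemic flavanones), the (S,S) catalyst should deliver hydride to the C4 face that places the new hydroxyl cis to the 2-aryl group, and only in the (2R,3R) enantiomer is this also the substrate's preferred face (anti to the axial C3–H, giving the all-equatorial 2,3-trans-3,4-trans alcohol), so that enantiomer should be reduced much faster and the (2S,3S) ketone is left behind.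

**Step 5**
Reactants: 13 (−)-epigallocatechin
Product: 14 (2R,3R)-5,7-bis(benzyloxy)-2-[3,4,5-tris(benzyloxy)phenyl]-3,4-dihydro-2H-chromen-3-ol
Conditions: BnBr (5.5 equiv), K2CO3, DMF, 0 → 23 °C, argon
Reagents that add atoms: benzyl bromide, BrCc1ccccc1
Why: Williamson etherification under carbonate selects the five phenols, which are far more acidic than the secondary 3-OH, and the two stereocentres of the chiral-pool flavan-3-ol are not touched at or below room temperature.

**Step 6**
Reactants: 12 (2R,3S,4R)-3,7-bis(benzyloxy)-2-[3,4,5-tris(benzyloxy)phenyl]-3,4-dihydro-2H-chromen-4-ol; 14 (2R,3R)-5,7-bis(benzyloxy)-2-[3,4,5-tris(benzyloxy)phenyl]-3,4-dihydro-2H-chromen-3-ol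
Product: 16 (2R,3S,4S)-3,7-bis(benzyloxy)-4-[(2R,3R)-5,7-bis(benzyloxy)-3-hydroxy-2-[3,4,5-tris(benzyloxy)phenyl]-3,4-dihydro-2H-chromen-8-yl]-2-[3,4,5-tris(benzyloxy)phenyl]-3,4-dihydro-2H-chromene, via flavan-4-yl cation 15 (not isolated)
Conditions: Me3SiOTf (0.3 equiv), 4 Å molecular sieves, CH2Cl2, −40 °C; 14 in excess (2.5 equiv)
Reagents that add atoms: none
Why: Lewis-acid ionisation of the C4 hydroxyl gives cation 15, stabilised by the para 7-benzyloxy group of ring A, which is captured in a Friedel–Crafts reaction by C8 of ring D of 14 (the usual reactive site of benzylated flavan-3-ols) from the face anti to the 3-benzyloxy group, which should set C4 as 3,4-trans (4S); any upper-unit enantiomer that escaped step 4 gives a diastereomer that is removed here by chromatography.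

**Step 7**
Reactants: 16 (2R,3S,4S)-3,7-bis(benzyloxy)-4-[(2R,3R)-5,7-bis(benzyloxy)-3-hydroxy-2-[3,4,5-tris(benzyloxy)phenyl]-3,4-dihydro-2H-chromen-8-yl]-2-[3,4,5-tris(benzyloxy)phenyl]-3,4-dihydro-2H-chromene
Product: 17 (2R,3S,4S)-4-[(2R,3R)-3,5,7-trihydroxy-2-(3,4,5-trihydroxyphenyl)-3,4-dihydro-2H-chromen-8-yl]-2-(3,4,5-trihydroxyphenyl)-3,4-dihydro-2H-chromene-3,7-diol (robinetinidol-(4α→8)-epigallocatechin)
Conditions: H2 (1 atm), Pd(OH)2/C, THF/MeOH/H2O, 23 °C; filtration and freeze-drying under argon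
Reagents that add atoms: none
Why: Hydrogenolysis should cleave all ten benzyl ethers as toluene, while the cyclic benzylic C2–O1 ether bonds and the doubly benzylic C4–C8 bond, which react far more slowly under these mild conditions, should survive, so no stereocentre is touched.

**Compound list**
1 | 4-(benzyloxy)-1-bromo-2-fluorobenzene | Fc1cc(OCc2ccccc2)ccc1Br | starting material
2 | 2-(benzyloxy)-N-methoxy-N-methylacetamide | CON(C)C(=O)COCc1ccccc1 | starting material
3 | [4-(benzyloxy)-2-fluorophenyl]lithium | [Li]c1ccc(OCc2ccccc2)cc1F | intermediate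
4 | lithium alkoxide of the tetrahedral adduct of 3 and 2 | CON(C)C(O[Li])(COCc1ccccc1)c1ccc(OCc2ccccc2)cc1F | intermediate
5 | 2-(benzyloxy)-1-[4-(benzyloxy)-2-fluorophenyl]ethan-1-one | O=C(COCc1ccccc1)c1ccc(OCc2ccccc2)cc1F | intermediate
6 | {[(1Z)-2-(benzyloxy)-1-[4-(benzyloxy)-2-fluorophenyl]ethenyl]oxy}trimethylsilane | C[Si](C)(C)O/C(=C\OCc1ccccc1)c1ccc(OCc2ccccc2)cc1F | intermediate
7 | 3,4,5-tris(benzyloxy)benzaldehyde | O=Cc1cc(OCc2ccccc2)c(OCc2ccccc2)c(OCc2ccccc2)c1 | starting material
8 | tetrabutylammonium (Z)-enolate of 5 | [O-]/C(=C\OCc1ccccc1)c1ccc(OCc2ccccc2)cc1F.CCCC[N+](CCCC)(CCCC)CCCC | intermediate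
9 | tetrabutylammonium 2-(benzyloxy)-3-[4-(benzyloxy)-2-fluorophenyl]-3-oxo-1-[3,4,5-tris(benzyloxy)phenyl]propan-1-olate (diastereomer mixture) | [O-]C(c1cc(OCc2ccccc2)c(OCc2ccccc2)c(OCc2ccccc2)c1)C(OCc1ccccc1)C(=O)c1ccc(OCc2ccccc2)cc1F.CCCC[N+](CCCC)(CCCC)CCCC | intermediate
10 | 2-(benzyloxy)-1-[4-(benzyloxy)-2-fluorophenyl]-3-[3,4,5-tris(benzyloxy)phenyl]-3-[(trimethylsilyl)oxy]propan-1-one (diastereomer mixture) | C[Si](C)(C)OC(c1cc(OCc2ccccc2)c(OCc2ccccc2)c(OCc2ccccc2)c1)C(OCc1ccccc1)C(=O)c1ccc(OCc2ccccc2)cc1F | intermediate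
11 | racemic trans-3,7-bis(benzyloxy)-2-[3,4,5-tris(benzyloxy)phenyl]-2,3-dihydro-4H-chromen-4-one ((2R,3R) enantiomer shown) | C(c1ccccc1)Oc1ccc2c(c1)O[C@H](c1cc(OCc3ccccc3)c(OCc3ccccc3)c(OCc3ccccc3)c1)[C@@H](OCc1ccccc1)C2=O | intermediate
12 | (2R,3S,4R)-3,7-bis(benzyloxy)-2-[3,4,5-tris(benzyloxy)phenyl]-3,4-dihydro-2H-chromen-4-ol (2,3-trans-3,4-trans) | C(c1ccccc1)Oc1ccc2c(c1)O[C@H](c1cc(OCc3ccccc3)c(OCc3ccccc3)c(OCc3ccccc3)c1)[C@@H](OCc1ccccc1)[C@@H]2O | intermediate
13 | (−)-epigallocatechin, (2R,3R)-2-(3,4,5-trihydroxyphenyl)-3,4-dihydro-2H-chromene-3,5,7-triol | Oc1cc(O)c2c(c1)O[C@H](c1cc(O)c(O)c(O)c1)[C@H](O)C2 | starting material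
14 | (2R,3R)-5,7-bis(benzyloxy)-2-[3,4,5-tris(benzyloxy)phenyl]-3,4-dihydro-2H-chromen-3-ol | C(c1ccccc1)Oc1cc(OCc3ccccc3)c2c(c1)O[C@H](c1cc(OCc3ccccc3)c(OCc3ccccc3)c(OCc3ccccc3)c1)[C@H](O)C2 | intermediate
15 | (2R,3S)-3,7-bis(benzyloxy)-2-[3,4,5-tris(benzyloxy)phenyl]-3,4-dihydro-2H-chromen-4-ylium trifluoromethanesulfonate | C(c1ccccc1)Oc1ccc2c(c1)O[C@H](c1cc(OCc3ccccc3)c(OCc3ccccc3)c(OCc3ccccc3)c1)[C@@H](OCc1ccccc1)[CH+]2.[O-]S(=O)(=O)C(F)(F)F | intermediate
16 | (2R,3S,4S)-3,7-bis(benzyloxy)-4-[(2R,3R)-5,7-bis(benzyloxy)-3-hydroxy-2-[3,4,5-tris(benzyloxy)phenyl]-3,4-dihydro-2H-chromen-8-yl]-2-[3,4,5-tris(benzyloxy)phenyl]-3,4-dihydro-2H-chromene | C(c1ccccc1)Oc1ccc2c(c1)O[C@H](c1cc(OCc3ccccc3)c(OCc3ccccc3)c(OCc3ccccc3)c1)[C@@H](OCc1ccccc1)[C@@H]2c1c(OCc3ccccc3)cc(OCc3ccccc3)c2c1O[C@H](c1cc(OCc3ccccc3)c(OCc3ccccc3)c(OCc3ccccc3)c1)[C@H](O)C2 | intermediate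
17 | (2R,3S,4S)-4-[(2R,3R)-3,5,7-trihydroxy-2-(3,4,5-trihydroxyphenyl)-3,4-dihydro-2H-chromen-8-yl]-2-(3,4,5-trihydroxyphenyl)-3,4-dihydro-2H-chromene-3,7-diol | Oc1ccc2c(c1)O[C@H](c1cc(O)c(O)c(O)c1)[C@@H](O)[C@@H]2c1c(O)cc(O)c2c1O[C@H](c1cc(O)c(O)c(O)c1)[C@H](O)C2 | target

**Step count and risks**
Total step count: 7. Longest linear sequence: 6 steps (steps 1, 2, 3, 4, 6, 7); step 5 is the side branch.

Step 3 (proposed new method). The fluoride relay may stall, for example if adventitious water traps fluoride so that the silyl aldol accumulates, or the aldolate may undergo β-elimination to a chalcone before ring closure. The fallback uses known chemistry in two separate stages; it sets out from 5 and comes back at 11. Compound 5 is deprotonated with LiN(SiMe3)2 in THF at −78 °C and combined with 7, and the lithium aldolate is quenched cold with AcOH. This allows isolation of 2-(benzyloxy)-1-[4-(benzyloxy)-2-fluorophenyl]-3-hydroxy-3-[3,4,5-tris(benzyloxy)phenyl]propan-1-one F1 as a diastereomer mixture. In a second flask KOtBu (1.0 equiv) in THF at 0 °C should close ring C by intramolecular SNAr, and a catalytic amount of DBU should equilibrate C3 to the trans ketone 11.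

Step 4. The rate difference between the two enantiomers may be too small if the 3-benzyloxy group overrides catalyst control, or the product may ionise at C4 in the formic acid medium. The fallback sets out from 11 and comes back at 16. Compound 11 is reduced without resolution (NaBH4, THF/MeOH, 0 °C) to the racemic alcohol rac-12 F2. F2 is coupled with enantiopure 14 under the conditions of step 6. This should give 16 together with the diastereomer that carries the mirror-image upper unit, (2S,3R,4R)-3,7-bis(benzyloxy)-4-[(2R,3R)-5,7-bis(benzyloxy)-3-hydroxy-2-[3,4,5-tris(benzyloxy)phenyl]-3,4-dihydro-2H-chromen-8-yl]-2-[3,4,5-tris(benzyloxy)phenyl]-3,4-dihydro-2H-chromene F3. Because the lower unit is a single enantiomer, 16 and F3 are diastereomers and are separated by chromatography, so the chiral-pool unit takes over the resolution.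

Step 6. The cation may be captured by the 3-OH oxygen or by C6 of 14, facial selectivity at the planar C4 cation may be poor, the cation may eliminate to a flav-3-ene, or 16 may be alkylated further. The fallback sets out from 12 and comes back at 16. Compound 12 is converted with benzyl mercaptan (BF3·OEt2 cat., CH2Cl2, −20 °C) into the bench-stable C4 donor (2R,3R,4R)-4-(benzylsulfanyl)-3,7-bis(benzyloxy)-2-[3,4,5-tris(benzyloxy)phenyl]-3,4-dihydro-2H-chromene F4 (either C4 epimer would serve). Thiophilic activation with AgBF4 in THF/CH2Cl2 at 0 °C in the presence of 14 should release the same cation slowly under non-protic conditions and give 16.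

**Further compounds**
F1 | step 3 | 2-(benzyloxy)-1-[4-(benzyloxy)-2-fluorophenyl]-3-hydroxy-3-[3,4,5-tris(benzyloxy)phenyl]propan-1-one (diastereomer mixture) | OC(c1cc(OCc2ccccc2)c(OCc2ccccc2)c(OCc2ccccc2)c1)C(OCc1ccccc1)C(=O)c1ccc(OCc2ccccc2)cc1F
F2 | step 4 | racemic 12, that is 12 plus its (2S,3R,4S) enantiomer (the enantiomer that the list does not hold is shown) | C(c1ccccc1)Oc1ccc2c(c1)O[C@@H](c1cc(OCc3ccccc3)c(OCc3ccccc3)c(OCc3ccccc3)c1)[C@H](OCc1ccccc1)[C@H]2O
F3 | step 4 | (2S,3R,4R)-3,7-bis(benzyloxy)-4-[(2R,3R)-5,7-bis(benzyloxy)-3-hydroxy-2-[3,4,5-tris(benzyloxy)phenyl]-3,4-dihydro-2H-chromen-8-yl]-2-[3,4,5-tris(benzyloxy)phenyl]-3,4-dihydro-2H-chromene | C(c1ccccc1)Oc1ccc2c(c1)O[C@@H](c1cc(OCc3ccccc3)c(OCc3ccccc3)c(OCc3ccccc3)c1)[C@H](OCc1ccccc1)[C@H]2c1c(OCc3ccccc3)cc(OCc3ccccc3)c2c1O[C@H](c1cc(OCc3ccccc3)c(OCc3ccccc3)c(OCc3ccccc3)c1)[C@H](O)C2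
F4 | step 6 | (2R,3R,4R)-4-(benzylsulfanyl)-3,7-bis(benzyloxy)-2-[3,4,5-tris(benzyloxy)phenyl]-3,4-dihydro-2H-chromene (2,3-trans-3,4-trans) | C(c1ccccc1)Oc1ccc2c(c1)O[C@H](c1cc(OCc3ccccc3)c(OCc3ccccc3)c(OCc3ccccc3)c1)[C@@H](OCc1ccccc1)[C@@H]2SCc1ccccc1
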